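**Retrosynthetic overview**

- Structural feature (germacrane numbering: ring C1–C10, C14 on C10, C15 on C4, lactone C12–O–C6, C11–C13 on C7): the lactone oxygen on C6 stands 1,3 to C1 of the Z C1=C10 alkene across C10. A C6–C10 bond would therefore divide the ten-membered ring into a cyclopentane (C6–C10) and a cycloheptane (C10, C1–C6), a hydroazulene 1,3-diol set up for Grob fragmentation.
- Target ⇒ (ketal hydrolysis, O8 acylation, PMB removal, C13 methylenation, C12 oxidation with lactonisation, C6 reduction) Z-cyclodecenone with a C6 ketone ⇒ (Grob fragmentation) cis-hydroazulene C6 tertiary alcohol C1 mesylate.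
- Hydroazulene ⇒ C5–C6 closure (SmI2 Barbier) and C10–C1 aldol between a C1–C5 iodo aldehyde and a regiodefined C10 enolate, made by conjugate reduction of a C10-methylidene cyclopentanone.
- Cyclopentanone ⇒ (1R,5S)-2-oxabicyclo[3.3.0]oct-6-en-3-one (C7, C8); iodo aldehyde ⇒ methyl (R)-3-hydroxy-2-methylpropanoate (C4) and tert-butyl acetate; side-chain acid ⇒ tert-butyl acrylate and acetaldehyde.
- Ring order: cyclopentane (from the lactone) → cycloheptane (C5–C6) → ten-membered ring (fragmentation) → γ-lactone.

Key step: step 19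

Remark: direct deprotonation of a 2-methylcyclopentanone that carries O8 would also take the C7 hydrogen and expel the C8 ether, so the C10 enolate is generated by hydride conjugate addition to the C10-methylidene ketone.
Remark: the (1R,5S) lactone and the (R) hydroxy ester are taken as commercial in the enantiomeric form shown; the side-chain acid is prepared in steps 25–28.

**Route**

Step 1
Reactants: 1 (1R,5S)-2-oxabicyclo[3.3.0]oct-6-en-3-one
Product: 2 (1R,2S)-2-(2-hydroxyethyl)cyclopent-3-en-1-ol
Conditions: LiAlH4, THF, 0 °C to rt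
Reagents that add atoms: none
Why: Hydride reduction of the γ-lactone should give the 1,4-diol without touching C7, C8 or the ring alkene, and it removes the enolisable ester before the base steps.

Step 2
Reactants: 2 diol
Product: 3 (1R,2S)-2-[2-(tert-butyldimethylsilyloxy)ethyl]cyclopent-3-en-1-ol
Conditions: TBSCl (1.05 equiv), imidazole, CH2Cl2, −10 °C
Reagents that add atoms: tert-butyldimethylsilyl chloride, CC(C)(C)[Si](C)(C)Cl
Why: Silylation with a bulky chlorosilane at low temperature should select the primary hydroxyl (O12) over the ring carbinol (O8).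

Step 3
Reactants: 3 mono-silyl ether
Product: 4 tert-butyl{2-[(1S,5R)-5-(4-methoxybenzyloxy)cyclopent-2-en-1-yl]ethoxy}dimethylsilane
Conditions: NaH, 4-MeOC6H4CH2Cl, Bu4NI (cat.), THF/DMF, 0 °C to rt
Reagents that add atoms: 4-methoxybenzyl chloride, COc1ccc(CCl)cc1
Why: Williamson etherification of the O8 alkoxide, done before the epoxidation so that no free hydroxyl directs the peracid.

Step 4
Reactants: 4 cyclopentene
Product: 5 (1S,2R,3R,5R)-2-[2-(tert-butyldimethylsilyloxy)ethyl]-3-(4-methoxybenzyloxy)-6-oxabicyclo[3.1.0]hexane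
Conditions: mCPBA, CH2Cl2, 0 °C
Reagents that add atoms: 3-chloroperoxybenzoic acid, O=C(OO)c1cccc(Cl)c1
Why: Prilezhaev epoxidation of the C6=C10 alkene should occur on the face opposite to the cis C7 chain and O8 ether, placing the oxirane trans to both.

Step 5
Reactants: 5 epoxide
Product: 6 (1R,2S,3R)-2-[2-(tert-butyldimethylsilyloxy)ethyl]-3-(4-methoxybenzyloxy)cyclopentan-1-ol
Conditions: LiBHEt3, THF, 0 °C to rt
Reagents that add atoms: none
Why: SN2 hydride opening should take place at C10, the oxirane carbon remote from the C7 branch (attack at C6 would be cis-vicinal to the side chain), which leaves the oxygen on C6.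

Step 6
Reactants: 6 alcohol
Product: 7 (2R,3R)-2-[2-(tert-butyldimethylsilyloxy)ethyl]-3-(4-methoxybenzyloxy)cyclopentan-1-one
Conditions: Dess–Martin periodinane, pyridine, CH2Cl2, 0 °C to rt
Reagents that add atoms: none
Why: Buffered Dess–Martin oxidation gives the β-alkoxy cyclopentanone without base, so C7 should not epimerise and O8 should not be eliminated.

Step 7
Reactants: 7 ketone
Product: 11 (2R,3R)-2-[2-(tert-butyldimethylsilyloxy)ethyl]-3-(4-methoxybenzyloxy)-5-methylidenecyclopentan-1-one, via lithium enolate 8 (not isolated), via Mannich base 9 (not isolated), via ammonium iodide 10 (not isolated)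
Conditions: LiN(i-Pr)2 (1.05 equiv), THF, −78 °C; [Me2N=CH2]I, −78 °C to rt; MeI, CH2Cl2/MeOH, rt; aq NaHCO3, CH2Cl2, rt
Reagents that add atoms: N,N-dimethylmethyleneiminium iodide, C=[N+](C)C.[I-]
Why: Kinetic deprotonation should take the α-methylene C10 and not the α-methine C7, and Mannich reaction, quaternisation and E1cB loss of trimethylamine then give the exocyclic enone, which can only form at C10.

Step 8
Reactants: 12 methyl (R)-3-hydroxy-2-methylpropanoate
Product: 13 methyl (R)-3-(tert-butyldimethylsilyloxy)-2-methylpropanoate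
Conditions: TBSCl, imidazole, DMF, 0 °C to rt
Reagents that add atoms: tert-butyldimethylsilyl chloride, CC(C)(C)[Si](C)(C)Cl
Why: Silyl protection masks the C5 hydroxyl for the Claisen condensation and does not involve the C4 stereocentre.

Step 9
Reactants: 13 silyl ether ester; 14 tert-butyl acetate
Product: 16 tert-butyl (4R)-5-(tert-butyldimethylsilyloxy)-4-methyl-3-oxopentanoate, via lithium enolate 15 (not isolated)
Conditions: LiN(i-Pr)2 (3 equiv), 14 (3 equiv), THF, −78 °C; then 13, −78 to −40 °C; AcOH quench
Reagents that add atoms: none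
Why: Crossed Claisen condensation of the tert-butyl acetate enolate with the methyl ester, in which the excess base holds the product as its C2 enolate and so should protect C4 from epimerisation.

Step 10
Reactants: 16 β-keto ester
Product: 17 tert-butyl 2-{2-[(2R)-1-(tert-butyldimethylsilyloxy)propan-2-yl]-1,3-dioxolan-2-yl}acetate
Conditions: Me3SiOCH2CH2OSiMe3, Me3SiOTf (cat.), CH2Cl2, −78 to −20 °C
Reagents that add atoms: 1,2-bis(trimethylsilyloxy)ethane, C[Si](C)(C)OCCO[Si](C)(C)C
Why: Silyl triflate-catalysed ketalisation runs aprotically at low temperature, which should spare the silyl ether, the tert-butyl ester and the α-stereocentre C4.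

Step 11
Reactants: 17 ketal silyl ether
Product: 18 tert-butyl 2-{2-[(2R)-1-hydroxypropan-2-yl]-1,3-dioxolan-2-yl}acetate
Conditions: Bu4NF, AcOH, THF, 0 °C to rt
Reagents that add atoms: none
Why: Fluoride cleaves the silyl ether, while the acetic acid buffer and the bulk of the tert-butyl ester should keep the C5 oxygen from lactonising.

Step 12
Reactants: 18 alcohol
Product: 19 tert-butyl 2-{2-[(2S)-1-iodopropan-2-yl]-1,3-dioxolan-2-yl}acetate
Conditions: I2, PPh3, imidazole, CH2Cl2, 0 °C to rt
Reagents that add atoms: iodine, II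
Why: Appel iodination of the primary alcohol; C4 is not a reacting centre and only its descriptor changes.

Step 13
Reactants: 19 iodo ester
Product: 20 2-{2-[(2S)-1-iodopropan-2-yl]-1,3-dioxolan-2-yl}ethan-1-ol
Conditions: i-Bu2AlH (3 equiv), CH2Cl2, −78 to 0 °C
Reagents that add atoms: none
Why: i-Bu2AlH reduces the tert-butyl ester to the primary alcohol and, unlike LiAlH4, should leave the primary C–I bond intact.

Step 14
Reactants: 20 iodo alcohol
Product: 21 2-{2-[(2S)-1-iodopropan-2-yl]-1,3-dioxolan-2-yl}acetaldehyde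
Conditions: Dess–Martin periodinane, pyridine, CH2Cl2, 0 °C
Reagents that add atoms: none
Why: Buffered Dess–Martin oxidation gives the β-ketal aldehyde without acid or base that could open the dioxolane by β-elimination; the aldehyde is used at once.

Step 15
Reactants: 11 enone; 21 iodo aldehyde
Product: 23 (2S,4R,5R)-5-[2-(tert-butyldimethylsilyloxy)ethyl]-2-[(1S)-1-hydroxy-2-{2-[(2S)-1-iodopropan-2-yl]-1,3-dioxolan-2-yl}ethyl]-4-(4-methoxybenzyloxy)-2-methylcyclopentan-1-one, via lithium enolate 22 (not isolated)
Conditions: LiBH(s-Bu)3 (1.0 equiv), THF, −78 °C; then 21, −78 °C; AcOH quench at −78 °C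
Reagents that add atoms: none
Why: Reductive aldol reaction in which conjugate hydride addition gives the C10 enolate regiospecifically; the aldehyde should add through a closed Zimmerman–Traxler transition state on the face opposite to the C7 chain and O8 (C10: methyl cis to the C7 chain) with its chain equatorial (C1: carbinol oxygen anti to C9, the S centre).

Step 16
Reactants: 23 aldol adduct
Product: 24 trimethylsilyl ether of 23 at O1
Conditions: Me3SiCl, imidazole, CH2Cl2, 0 °C
Reagents that add atoms: chlorotrimethylsilane, C[Si](C)(C)Cl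
Why: Silylation removes the carbinol proton, which would quench the organosamarium of the next step, and blocks retro-aldol cleavage.

Step 17
Reactants: 24 iodo ketone
Product: 26 cis-hydroazulene 1,6-diol, via silyl ether 25 (not isolated)
Conditions: SmI2 (3 equiv), HMPA, THF, 0 °C, slow addition of 24; then K2CO3, MeOH, rt
Reagents that add atoms: none
Why: Intramolecular Barbier reaction in which SmI2 (divalent samarium) reduces the C5–I bond and the organosamarium adds to the C6 ketone (7-exo-trig) from the face carrying the C10 tether, opposite to the C7 chain, which should fix the cis ring fusion (6-OH cis to C14); methanolysis then removes only the trimethylsilyl group.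

Step 18
Reactants: 26 diol
Product: 27 cis-hydroazulene C6 alcohol C1 mesylate
Conditions: MeSO2Cl (1.3 equiv), Et3N, CH2Cl2, −10 °C
Reagents that add atoms: methanesulfonyl chloride, CS(=O)(=O)Cl
Why: Sulfonylation via sulfene reaches the secondary C1 hydroxyl, whereas the tertiary C6 hydroxyl should not react at this temperature.

Step 19
Reactants: 27 hydroxy mesylate
Product: 29 Z-cyclodecenone with C6 ketone, via potassium alkoxide 28 (not isolated)
Conditions: KOt-Bu (1.1 equiv), THF, 0 °C; pH 7 buffer quench
Reagents that add atoms: none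
Why: KOt-Bu turns the tertiary C6 hydroxyl into alkoxide 28, whose oxygen lone pair pushes into the C6–C10 bond; that bond breaks as the C10=C1 π bond forms and mesylate leaves C1, one concerted antiperiplanar step. The closest known reaction type is the Grob fragmentation of a cyclic 1,3-diol monosulfonate to a medium-ring cycloalkenone. No ring is closed in the usual sense: the ten-membered ring is set free by cutting the bond shared by the cyclopentane and the cycloheptane, so the entropic and transannular cost of a medium-ring closure is avoided. No stereocentre is formed; C4, C7 and C8 are spectators, and C1, C6 and C10 become trigonal. The selectivity needed is alkene geometry: the C1–O bond is trans to the angular methyl C14, so in the cis-fused conformer where both are pseudo-equatorial on the seven-membered ring it lies anti to C6–C10 with C2 gauche to C9 and anti to C14, and this arrangement is carried into the Z alkene. The quaternary C10 has no hydrogen and the C3 ketal removes acidity at C2, which closes the elimination exits, and barely more than one equivalent of base at 0 °C should limit enolisation of the released β-alkoxy ketone toward C7.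

Step 20
Reactants: 29 cyclodecenone
Product: 30 (6R)-alcohol
Conditions: NaBH4, MeOH/CH2Cl2, −40 °C
Reagents that add atoms: none
Why: Substrate-controlled carbonyl reduction in which hydride is expected to enter from the outer face of the ten-membered ring in the conformer that holds the C6 carbonyl anti to the C8–O dipole with the C7 chain peripheral, which should give the 6R alcohol (O6 trans to C11).

Step 21
Reactants: 30 silyl ether alcohol
Product: 31 6,12-diol
Conditions: Bu4NF, THF, 0 °C to rt
Reagents that add atoms: none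
Why: Fluoride cleaves the primary silyl ether, while the ketal, the PMB ether and the alkene are inert.

Step 22
Reactants: 31 diol
Product: 32 saturated 12,6-lactone
Conditions: TEMPO (cat.), PhI(OAc)2, CH2Cl2, rt
Reagents that add atoms: none
Why: Oxidative lactonisation in which the oxoammonium species oxidises the primary C12 alcohol faster than the secondary one, the aldehyde closes to the lactol with O6 and is oxidised on to the γ-lactone, with C6 and C7 unchanged (trans fusion).

Step 23
Reactants: 32 lactone
Product: 36 α-methylene lactone, via lithium enolate 33 (not isolated), via Mannich base 34 (not isolated), via ammonium iodide 35 (not isolated)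
Conditions: LiN(i-Pr)2 (1.1 equiv), THF, −78 °C; [Me2N=CH2]I, −78 °C to rt; MeI, MeOH, rt; aq NaHCO3, CH2Cl2, rt
Reagents that add atoms: N,N-dimethylmethyleneiminium iodide, C=[N+](C)C.[I-]
Why: Mannich reaction of the lactone enolate at C11 (the only acidic site while C3 is a ketal), quaternisation and elimination should install the C11=C13 methylene.

Step 24
Reactants: 36 PMB ether
Product: 37 C8 alcohol
Conditions: DDQ, CH2Cl2/pH 7 buffer, 0 °C
Reagents that add atoms: none
Why: Oxidative cleavage of the electron-rich benzyl ether by DDQ, which should not attack the trisubstituted alkene, the ketal or the methylene lactone.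

Step 25
Reactants: 38 tert-butyl acrylate; 39 acetaldehyde
Product: 40 tert-butyl 3-hydroxy-2-methylidenebutanoate (racemic)
Conditions: DABCO, dioxane/H2O, rt
Reagents that add atoms: none
Why: Morita–Baylis–Hillman reaction; the racemic carbinol centre is removed in step 27.

Step 26
Reactants: 40 allylic alcohol
Product: 41 tert-butyl 3-acetoxy-2-methylidenebutanoate
Conditions: Ac2O, Et3N, DMAP (cat.), CH2Cl2, 0 °C
Reagents that add atoms: acetic anhydride, CC(=O)OC(C)=O
Why: Routine acetylation of the secondary allylic alcohol.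

Step 27
Reactants: 41 allylic acetate
Product: 42 tert-butyl (2E)-2-(acetoxymethyl)but-2-enoate
Conditions: DABCO (cat.), THF, reflux
Reagents that add atoms: none
Why: Amine-mediated SN2′/SN2′ allylic transposition of acetate, which under equilibration should favour the conjugated trisubstituted ester with the methyl trans to the ester group (E).

Step 28
Reactants: 42 tert-butyl ester
Product: 43 (2E)-2-(acetoxymethyl)but-2-enoic acid
Conditions: CF3CO2H, CH2Cl2, 0 °C to rt
Reagents that add atoms: none
Why: Acidolysis of the tert-butyl ester, which leaves the primary acetate and the alkene geometry alone.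

Step 29
Reactants: 37 C8 alcohol; 43 acid
Product: 45 C8 ester with C3 ketal, via mixed anhydride 44 (not isolated)
Conditions: 43 (1.5 equiv), 2,4,6-Cl3C6H2COCl, Et3N, toluene, rt; then 37, DMAP, rt
Reagents that add atoms: none
Why: Yamaguchi esterification, which acylates the hindered secondary O8 under mild base that should not translactonise to O8 or isomerise the already E-configured enoate.

Step 30
Reactants: 45 ketal ester
Product: 46 target CNP0265140.1
Conditions: PPTS, acetone/H2O (9:1), 45 °C
Reagents that add atoms: water, O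
Why: Mild acid-catalysed ketal hydrolysis should free the C3 ketone without moving the β,γ C1=C10 alkene into conjugation, epimerising C4 or cleaving the esters.

**Compound list**

1 | (1R,5S)-2-oxabicyclo[3.3.0]oct-6-en-3-one | O=C1C[C@H]2C=CC[C@H]2O1 | starting material
2 | (1R,2S)-2-(2-hydroxyethyl)cyclopent-3-en-1-ol | OCC[C@H]1C=CC[C@H]1O | intermediate
3 | (1R,2S)-2-[2-(tert-butyldimethylsilyloxy)ethyl]cyclopent-3-en-1-ol | CC(C)(C)[Si](C)(C)OCC[C@H]1C=CC[C@H]1O | intermediate
4 | tert-butyl{2-[(1S,5R)-5-(4-methoxybenzyloxy)cyclopent-2-en-1-yl]ethoxy}dimethylsilane | CC(C)(C)[Si](C)(C)OCC[C@H]1C=CC[C@H]1OCc1ccc(OC)cc1 | intermediate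
5 | (1S,2R,3R,5R)-2-[2-(tert-butyldimethylsilyloxy)ethyl]-3-(4-methoxybenzyloxy)-6-oxabicyclo[3.1.0]hexane (oxirane trans to both substituents) | CC(C)(C)[Si](C)(C)OCC[C@H]1[C@@H]2O[C@@H]2C[C@H]1OCc1ccc(OC)cc1 | intermediate
6 | (1R,2S,3R)-2-[2-(tert-butyldimethylsilyloxy)ethyl]-3-(4-methoxybenzyloxy)cyclopentan-1-ol | CC(C)(C)[Si](C)(C)OCC[C@H]1[C@H](O)CC[C@H]1OCc1ccc(OC)cc1 | intermediate
7 | (2R,3R)-2-[2-(tert-butyldimethylsilyloxy)ethyl]-3-(4-methoxybenzyloxy)cyclopentan-1-one | CC(C)(C)[Si](C)(C)OCC[C@H]1C(=O)CC[C@H]1OCc1ccc(OC)cc1 | intermediate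
8 | lithium enolate of 7 (C6–OLi, C6=C10) | CC(C)(C)[Si](C)(C)OCC[C@H]1C([O-])=CC[C@H]1OCc1ccc(OC)cc1.[Li+] | intermediate
9 | Mannich base, 5-[(dimethylamino)methyl] derivative of 7 (C10 epimers) | CC(C)(C)[Si](C)(C)OCC[C@H]1C(=O)C(CN(C)C)C[C@H]1OCc1ccc(OC)cc1 | intermediate
10 | trimethylammonium iodide from 9 | CC(C)(C)[Si](C)(C)OCC[C@H]1C(=O)C(C[N+](C)(C)C)C[C@H]1OCc1ccc(OC)cc1.[I-] | intermediate
11 | (2R,3R)-2-[2-(tert-butyldimethylsilyloxy)ethyl]-3-(4-methoxybenzyloxy)-5-methylidenecyclopentan-1-one | CC(C)(C)[Si](C)(C)OCC[C@H]1C(=O)C(=C)C[C@H]1OCc1ccc(OC)cc1 | intermediate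
12 | methyl (R)-3-hydroxy-2-methylpropanoate | OC[C@@H](C)C(=O)OC | starting material
13 | methyl (R)-3-(tert-butyldimethylsilyloxy)-2-methylpropanoate | CC(C)(C)[Si](C)(C)OC[C@@H](C)C(=O)OC | intermediate
14 | tert-butyl acetate | CC(=O)OC(C)(C)C | starting material
15 | lithium 1-tert-butoxyethen-1-olate | [Li+].[O-]C(=C)OC(C)(C)C | intermediate
16 | tert-butyl (4R)-5-(tert-butyldimethylsilyloxy)-4-methyl-3-oxopentanoate | CC(C)(C)[Si](C)(C)OC[C@@H](C)C(=O)CC(=O)OC(C)(C)C | intermediate
17 | tert-butyl 2-{2-[(2R)-1-(tert-butyldimethylsilyloxy)propan-2-yl]-1,3-dioxolan-2-yl}acetate | CC(C)(C)[Si](C)(C)OC[C@@H](C)C1(CC(=O)OC(C)(C)C)OCCO1 | intermediate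
18 | tert-butyl 2-{2-[(2R)-1-hydroxypropan-2-yl]-1,3-dioxolan-2-yl}acetate | OC[C@@H](C)C1(CC(=O)OC(C)(C)C)OCCO1 | intermediate
19 | tert-butyl 2-{2-[(2S)-1-iodopropan-2-yl]-1,3-dioxolan-2-yl}acetate | IC[C@@H](C)C1(CC(=O)OC(C)(C)C)OCCO1 | intermediate
20 | 2-{2-[(2S)-1-iodopropan-2-yl]-1,3-dioxolan-2-yl}ethan-1-ol | IC[C@@H](C)C1(CCO)OCCO1 | intermediate
21 | 2-{2-[(2S)-1-iodopropan-2-yl]-1,3-dioxolan-2-yl}acetaldehyde | IC[C@@H](C)C1(CC=O)OCCO1 | intermediate
22 | lithium enolate from 11 (C6–OLi, C6=C10, methyl on C10) | CC(C)(C)[Si](C)(C)OCC[C@H]1C([O-])=C(C)C[C@H]1OCc1ccc(OC)cc1.[Li+] | intermediate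
23 | (2S,4R,5R)-5-[2-(tert-butyldimethylsilyloxy)ethyl]-2-[(1S)-1-hydroxy-2-{2-[(2S)-1-iodopropan-2-yl]-1,3-dioxolan-2-yl}ethyl]-4-(4-methoxybenzyloxy)-2-methylcyclopentan-1-one | CC(C)(C)[Si](C)(C)OCC[C@H]1C(=O)[C@](C)([C@@H](O)CC2(OCCO2)[C@H](C)CI)C[C@H]1OCc1ccc(OC)cc1 | intermediate
24 | O1-trimethylsilyl ether of 23 | CC(C)(C)[Si](C)(C)OCC[C@H]1C(=O)[C@](C)([C@@H](O[Si](C)(C)C)CC2(OCCO2)[C@H](C)CI)C[C@H]1OCc1ccc(OC)cc1 | intermediate
25 | cis-fused hydroazulene (bicyclo[5.3.0]decane, C6–C10 bond): 6-OH, 10-CH3, C7 CH2CH2OTBS, 8-OPMB and 4-CH3 on the α face, 1-OSiMe3 on the β face, C3 ethylene ketal | C[C@@]12C[C@@H](OCc3ccc(OC)cc3)[C@@H](CCO[Si](C)(C)C(C)(C)C)[C@]1(O)C[C@@H](C)C3(OCCO3)C[C@@H]2O[Si](C)(C)C | intermediate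
26 | cis-hydroazulene 1,6-diol: as 25 with 1-OH on the β face | C[C@@]12C[C@@H](OCc3ccc(OC)cc3)[C@@H](CCO[Si](C)(C)C(C)(C)C)[C@]1(O)C[C@@H](C)C3(OCCO3)C[C@@H]2O | intermediate
27 | cis-hydroazulene C6 alcohol C1 mesylate: as 26 with 1-OSO2CH3 on the β face (trans to C14) | C[C@@]12C[C@@H](OCc3ccc(OC)cc3)[C@@H](CCO[Si](C)(C)C(C)(C)C)[C@]1(O)C[C@@H](C)C3(OCCO3)C[C@@H]2OS(C)(=O)=O | intermediate
28 | potassium C6 alkoxide of 27 | C[C@@]12C[C@@H](OCc3ccc(OC)cc3)[C@@H](CCO[Si](C)(C)C(C)(C)C)[C@]1([O-])C[C@@H](C)C3(OCCO3)C[C@@H]2OS(C)(=O)=O.[K+] | intermediate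
29 | Z-cyclodecenone: C6 ketone, Z C1=C10, C3 ethylene ketal, (4R)-CH3, (7R)-CH2CH2OTBS, (8R)-OPMB | O=C1C[C@@H](C)C2(OCCO2)C/C=C(/C)C[C@@H](OCc2ccc(OC)cc2)[C@H]1CCO[Si](C)(C)C(C)(C)C | intermediate
30 | (4R,6R,7S,8R)-C6 alcohol of 29 (O6 trans to C11) | O[C@@H]1C[C@@H](C)C2(OCCO2)C/C=C(/C)C[C@@H](OCc2ccc(OC)cc2)[C@H]1CCO[Si](C)(C)C(C)(C)C | intermediate
31 | (4R,6R,7S,8R)-6,12-diol | O[C@@H]1C[C@@H](C)C2(OCCO2)C/C=C(/C)C[C@@H](OCc2ccc(OC)cc2)[C@H]1CCO | intermediate
32 | (4R,6R,7R,8R)-12,6-lactone with CH2 at C11, C3 ketal, 8-OPMB | O=C1O[C@@H]2C[C@@H](C)C3(OCCO3)C/C=C(/C)C[C@@H](OCc3ccc(OC)cc3)[C@H]2C1 | intermediate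
33 | lithium enolate of 32 (C11=C12–OLi) | [Li+].[O-]C1O[C@@H]2C[C@@H](C)C3(OCCO3)C/C=C(/C)C[C@@H](OCc3ccc(OC)cc3)[C@H]2C=1 | intermediate
34 | Mannich base, 11-[(dimethylamino)methyl] lactone (C11 epimers) | CN(C)CC1C(=O)O[C@@H]2C[C@@H](C)C3(OCCO3)C/C=C(/C)C[C@@H](OCc3ccc(OC)cc3)[C@@H]12 | intermediate
35 | trimethylammonium iodide from 34 | C[N+](C)(C)CC1C(=O)O[C@@H]2C[C@@H](C)C3(OCCO3)C/C=C(/C)C[C@@H](OCc3ccc(OC)cc3)[C@@H]12.[I-] | intermediate
36 | (4R,6R,7R,8R)-α-methylene lactone with C3 ketal and 8-OPMB | C=C1C(=O)O[C@@H]2C[C@@H](C)C3(OCCO3)C/C=C(/C)C[C@@H](OCc3ccc(OC)cc3)[C@@H]12 | intermediate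
37 | (4R,6R,7R,8R)-α-methylene lactone with C3 ketal and free 8-OH | C=C1C(=O)O[C@@H]2C[C@@H](C)C3(OCCO3)C/C=C(/C)C[C@@H](O)[C@@H]12 | intermediate
38 | tert-butyl acrylate | C=CC(=O)OC(C)(C)C | starting material
39 | acetaldehyde | CC=O | starting material
40 | tert-butyl 3-hydroxy-2-methylidenebutanoate (racemic) | CC(O)C(=C)C(=O)OC(C)(C)C | intermediate
41 | tert-butyl 3-acetoxy-2-methylidenebutanoate (racemic) | CC(OC(C)=O)C(=C)C(=O)OC(C)(C)C | intermediate
42 | tert-butyl (2E)-2-(acetoxymethyl)but-2-enoate | C/C=C(\COC(C)=O)C(=O)OC(C)(C)C | intermediate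
43 | (2E)-2-(acetoxymethyl)but-2-enoic acid | C/C=C(\COC(C)=O)C(=O)O | intermediate
44 | mixed anhydride of 43 with 2,4,6-trichlorobenzoic acid | C/C=C(\COC(C)=O)C(=O)OC(=O)c1c(Cl)cc(Cl)cc1Cl | intermediate
45 | (4R,6R,7S,8R)-8-[(2E)-2-(acetoxymethyl)but-2-enoyloxy] α-methylene lactone with C3 ethylene ketal | C=C1C(=O)O[C@@H]2C[C@@H](C)C3(OCCO3)C/C=C(/C)C[C@@H](OC(=O)/C(=C/C)COC(C)=O)[C@@H]12 | intermediate
46 | CNP0265140.1, (1(10)Z,4R,6R,7S,8R)-8-[(2E)-2-(acetoxymethyl)but-2-enoyloxy]-3-oxogermacra-1(10),11(13)-dien-12,6-olide | C=C1C(=O)O[C@@H]2C[C@@H](C)C(=O)C/C=C(/C)C[C@@H](OC(=O)/C(=C/C)COC(C)=O)[C@@H]12 | target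

**Step count and risks**

Total: 30 steps. Longest linear sequence: 19 steps (steps 1–7, 15–24, 29, 30; the branch through steps 8–14 is equally long).

Steps most likely to fail:

1. Step 15 (reductive aldol). The congested aldolate may revert, and the facial preference at the aldehyde carbon may be poor, so that the C1 carbinol forms as a mixture; the C1 configuration later decides the alkene geometry. Fallback: the C1 epimers are carried together through steps 16 and 17 to diol 26. Setting out from 26 as that mixture, Dess–Martin oxidation of the secondary C1 hydroxyl (the tertiary C6 hydroxyl is inert) should give the β-hydroxy ketone F1. Hydroxyl-directed reduction with Me4NBH(OAc)3 in MeCN/AcOH at −20 °C (Evans–Saksena, 1,3-anti) then delivers hydride from the face of the C6 oxygen and should return a single diol with O1 trans to O6 and C14, rejoining the route at 26.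

2. Step 17 (Barbier closure of the seven-membered ring). The C5–I bond may be reduced to C–H, or the C6 ketone may react through its ketyl, before the ring closes. Fallback: a polar closure in place of the single-electron one. Setting out from 24, iodine–lithium exchange with t-BuLi (2.1 equiv) in Et2O/pentane at −100 °C is faster than carbonyl addition or enolisation, and the primary alkyllithium should add to the neighbouring C6 ketone from the tether face to give 25 as its lithium alkoxide. The same methanolysis (K2CO3, MeOH) rejoins the route at 26.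

3. Step 19 (fragmentation). The β-alkoxy ketone released in a basic medium may enolise toward C7, losing 4-methoxybenzyl oxide or epimerising C7, and the alkoxide may alkylate at C1 to an oxetane if the antiperiplanar conformer is thinly populated. Fallback: a hydride-triggered fragmentation coupled with reduction. Setting out from 27, LiAlH4 in THF (0 °C to rt) forms the C6 alkoxyaluminate, which should undergo the same C6–C10 cleavage, and the ketone is reduced as it forms, so no free β-alkoxy ketone meets base. This merges steps 19 and 20 and rejoins the route at 30.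

**Further compounds**

F1 | step 15 | cis-hydroazulene 6-hydroxy-1-ketone (26 with C1 oxidised to the ketone) | C[C@@]12C[C@@H](OCc3ccc(OC)cc3)[C@@H](CCO[Si](C)(C)C(C)(C)C)[C@]1(O)C[C@@H](C)C3(OCCO3)CC2=O
F0 | step 17 | none | none
F0 | step 19 | none | none
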